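**Retrosynthetic overview**
1. Target 17 ⇐ tris-MOM ether 16 ⇐ 3,5-dibromide 14 + 2 × prenyl-Bpin 15 (double Suzuki–Miyaura prenylation; phenols unmasked last).
2. 14 ⇐ resorcylate 11 by ring dibromination and exchange of the side-chain benzyl ether for MOM.
3. 11 ⇐ cyclohexane-1,3-dione ester 9 by bromination–dehydrobromination (aromatisation).
4. 9 ⇐ enone 6 + dimethyl malonate 7: intermolecular Michael addition (C1–C6 bond, key step) followed by ring-closing Claisen condensation.
5. 6 ⇐ aldehyde 4 + acetonyl ylide 5; 4 from methyl 3-(4-hydroxyphenyl)propanoate 1. The hydroxyphenyl ring is bought; the resorcylate ring is the only ring made (step 5) and is aromatised in step 6.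

Assumption: the target has no stereocentre and no stereogenic double bond, so it is made exactly as drawn and no enantiocontrol is needed.

**Step 1**
Reactants: 1 methyl 3-(4-hydroxyphenyl)propanoate
Product: 2 methyl 3-[4-(benzyloxy)phenyl]propanoate
Conditions: BnBr (1.1 equiv), K2CO3 (1.5 equiv), acetone, reflux
Reagents that add atoms: benzyl bromide, BrCc1ccccc1
Why: Williamson ether synthesis (SN2 of the phenoxide on a benzylic bromide) gives an ether that withstands methoxide, hydride, the ylide and HBr/DMF in the following steps.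

**Step 2**
Reactants: 2 methyl 3-[4-(benzyloxy)phenyl]propanoate
Product: 3 3-[4-(benzyloxy)phenyl]propan-1-ol
Conditions: LiAlH4, THF, 0 °C to rt; H2O quench
Reagents that add atoms: none
Why: Hydride reduction of the ester to the primary alcohol is cleaner than a direct partial reduction to the aldehyde.

**Step 3**
Reactants: 3 3-[4-(benzyloxy)phenyl]propan-1-ol
Product: 4 3-[4-(benzyloxy)phenyl]propanal
Conditions: TEMPO (10 mol %), PhI(OAc)2 (1.1 equiv), CH2Cl2, rt
Reagents that add atoms: none
Why: TEMPO/oxoammonium-catalysed alcohol oxidation stops at the aldehyde and leaves the aryl ether untouched.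

**Step 4**
Reactants: 4 3-[4-(benzyloxy)phenyl]propanal; 5 1-(triphenyl-λ5-phosphanylidene)propan-2-one
Product: 6 (E)-6-[4-(benzyloxy)phenyl]hex-3-en-2-one
Conditions: toluene, 80 °C
Reagents that add atoms: none
Why: Wittig olefination with a stabilised ylide gives the (E)-enone without self-aldol of the enolisable aldehyde; the alkene geometry is lost later and is not critical.

**Step 5**
Reactants: 6 (E)-6-[4-(benzyloxy)phenyl]hex-3-en-2-one; 7 dimethyl malonate
Product: 9 methyl 6-{2-[4-(benzyloxy)phenyl]ethyl}-2-hydroxy-4-oxocyclohex-2-ene-1-carboxylate (racemic), via Michael adduct 8 (not isolated)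
Conditions: NaOMe (1.2 equiv), MeOH, reflux; then 1 M HCl, 0 °C
Reagents that add atoms: none
Why: Intermolecular Michael addition of the malonate anion to the enone β-carbon makes the C1–C6 bond, and the methyl-ketone enolate of 8 then closes the six-membered ring by Claisen (Dieckmann-type) condensation, driven by the stable 1,3-dione enolate; the two stereocentres form racemic and are erased in step 6.

**Step 6**
Reactants: 9 methyl 6-{2-[4-(benzyloxy)phenyl]ethyl}-2-hydroxy-4-oxocyclohex-2-ene-1-carboxylate
Product: 11 methyl 6-{2-[4-(benzyloxy)phenyl]ethyl}-2,4-dihydroxybenzoate, via bromodione 10 (not isolated)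
Conditions: Br2 (1.0 equiv), DMF, 0 °C, then 80 °C
Reagents that add atoms: none
Why: Bromination of the dione enol at C3 followed by thermal dehydrobromination through the dienol and tautomerisation aromatises the ring; the single equivalent of Br2 is consumed by the enol before it can attack the aryl ether ring.

**Step 7**
Reactants: 11 methyl 6-{2-[4-(benzyloxy)phenyl]ethyl}-2,4-dihydroxybenzoate
Product: 12 methyl 6-{2-[4-(benzyloxy)phenyl]ethyl}-3,5-dibromo-2,4-dihydroxybenzoate
Conditions: NBS (2.05 equiv), MeCN, 0 °C, dark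
Reagents that add atoms: N-bromosuccinimide, O=C1CCC(=O)N1Br
Why: Electrophilic aromatic bromination takes the only two free positions (C3, C5) of the dihydroxylated ring, which is far more reactive than the mono-alkoxy ring carrying the benzyl ether.

**Step 8**
Reactants: 12 methyl 6-{2-[4-(benzyloxy)phenyl]ethyl}-3,5-dibromo-2,4-dihydroxybenzoate
Product: 13 methyl 3,5-dibromo-2,4-dihydroxy-6-[2-(4-hydroxyphenyl)ethyl]benzoate
Conditions: BCl3 (4 equiv), pentamethylbenzene (3 equiv), CH2Cl2, −78 to −40 °C; MeOH quench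
Reagents that add atoms: none
Why: Lewis-acid debenzylation with a non-basic benzyl-cation scavenger spares the C–Br bonds (hydrogenolysis would not) and is done here because no acid-sensitive prenyl group is present yet.

**Step 9**
Reactants: 13 methyl 3,5-dibromo-2,4-dihydroxy-6-[2-(4-hydroxyphenyl)ethyl]benzoate
Product: 14 methyl 3,5-dibromo-2,4-bis(methoxymethoxy)-6-{2-[4-(methoxymethoxy)phenyl]ethyl}benzoate
Conditions: NaH (4 equiv), MOMCl (4 equiv), DMF, 0 °C to rt
Reagents that add atoms: chloromethyl methyl ether, COCCl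
Why: O-alkylation of the three sodium phenoxides with the small, very reactive MOM chloride protects even the hindered and hydrogen-bonded hydroxyls with a base-stable group for the coupling.

**Step 10**
Reactants: 14 methyl 3,5-dibromo-2,4-bis(methoxymethoxy)-6-{2-[4-(methoxymethoxy)phenyl]ethyl}benzoate; 15 4,4,5,5-tetramethyl-2-(3-methylbut-2-en-1-yl)-1,3,2-dioxaborolane (3 equiv)
Product: 16 methyl 2,4-bis(methoxymethoxy)-6-{2-[4-(methoxymethoxy)phenyl]ethyl}-3,5-bis(3-methylbut-2-en-1-yl)benzoate
Conditions: Pd-PEPPSI-IPent (5 mol %), 5 M aq KOH, THF, 70 °C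
Reagents that add atoms: none
Why: Double Suzuki–Miyaura allyl–aryl coupling with a bulky NHC–Pd catalyst reaches the di-ortho-substituted positions and reductively eliminates at the unhindered CH2 terminus to give the linear prenyl groups, while the flanked methyl ester resists hydroxide.

**Step 11**
Reactants: 16 methyl 2,4-bis(methoxymethoxy)-6-{2-[4-(methoxymethoxy)phenyl]ethyl}-3,5-bis(3-methylbut-2-en-1-yl)benzoate
Product: 17 methyl 2,4-dihydroxy-6-[2-(4-hydroxyphenyl)ethyl]-3,5-bis(3-methylbut-2-en-1-yl)benzoate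
Conditions: 3 M aq HCl, MeOH, 45 °C, stopped at full conversion
Reagents that add atoms: none
Why: Acid-catalysed acetal cleavage (transacetalisation to dimethoxymethane) frees the three phenols under conditions mild enough to leave the prenyl alkenes and the methyl ester intact.

**Compound list**
1 | methyl 3-(4-hydroxyphenyl)propanoate | COC(=O)CCc1ccc(O)cc1 | starting material
2 | methyl 3-[4-(benzyloxy)phenyl]propanoate | COC(=O)CCc1ccc(OCc2ccccc2)cc1 | intermediate
3 | 3-[4-(benzyloxy)phenyl]propan-1-ol | OCCCc1ccc(OCc2ccccc2)cc1 | intermediate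
4 | 3-[4-(benzyloxy)phenyl]propanal | O=CCCc1ccc(OCc2ccccc2)cc1 | intermediate
5 | 1-(triphenyl-λ5-phosphanylidene)propan-2-one | CC(=O)C=P(c1ccccc1)(c1ccccc1)c1ccccc1 | starting material
6 | (E)-6-[4-(benzyloxy)phenyl]hex-3-en-2-one | CC(=O)/C=C/CCc1ccc(OCc2ccccc2)cc1 | intermediate
7 | dimethyl malonate | COC(=O)CC(=O)OC | starting material
8 | dimethyl 2-{1-[4-(benzyloxy)phenyl]-5-oxohexan-3-yl}propanedioate (racemic Michael adduct) | COC(=O)C(C(=O)OC)C(CCc1ccc(OCc2ccccc2)cc1)CC(C)=O | intermediate (not isolated)
9 | methyl 6-{2-[4-(benzyloxy)phenyl]ethyl}-2-hydroxy-4-oxocyclohex-2-ene-1-carboxylate (racemic, enol form of the 2,4-dione) | COC(=O)C1C(CCc2ccc(OCc3ccccc3)cc2)CC(=O)C=C1O | intermediate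
10 | methyl 6-{2-[4-(benzyloxy)phenyl]ethyl}-3-bromo-2-hydroxy-4-oxocyclohex-2-ene-1-carboxylate (racemic bromodione) | COC(=O)C1C(CCc2ccc(OCc3ccccc3)cc2)CC(=O)C(Br)=C1O | intermediate (not isolated)
11 | methyl 6-{2-[4-(benzyloxy)phenyl]ethyl}-2,4-dihydroxybenzoate | COC(=O)c1c(O)cc(O)cc1CCc1ccc(OCc2ccccc2)cc1 | intermediate
12 | methyl 6-{2-[4-(benzyloxy)phenyl]ethyl}-3,5-dibromo-2,4-dihydroxybenzoate | COC(=O)c1c(O)c(Br)c(O)c(Br)c1CCc1ccc(OCc2ccccc2)cc1 | intermediate
13 | methyl 3,5-dibromo-2,4-dihydroxy-6-[2-(4-hydroxyphenyl)ethyl]benzoate | COC(=O)c1c(O)c(Br)c(O)c(Br)c1CCc1ccc(O)cc1 | intermediate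
14 | methyl 3,5-dibromo-2,4-bis(methoxymethoxy)-6-{2-[4-(methoxymethoxy)phenyl]ethyl}benzoate | COCOc1ccc(CCc2c(Br)c(OCOC)c(Br)c(OCOC)c2C(=O)OC)cc1 | intermediate
15 | 4,4,5,5-tetramethyl-2-(3-methylbut-2-en-1-yl)-1,3,2-dioxaborolane (prenyl-Bpin) | CC(C)=CCB1OC(C)(C)C(C)(C)O1 | starting material
16 | methyl 2,4-bis(methoxymethoxy)-6-{2-[4-(methoxymethoxy)phenyl]ethyl}-3,5-bis(3-methylbut-2-en-1-yl)benzoate | COCOc1ccc(CCc2c(CC=C(C)C)c(OCOC)c(CC=C(C)C)c(OCOC)c2C(=O)OC)cc1 | intermediate
17 | methyl 2,4-dihydroxy-6-[2-(4-hydroxyphenyl)ethyl]-3,5-bis(3-methylbut-2-en-1-yl)benzoate (CNP0133671.0) | COC(=O)c1c(O)c(CC=C(C)C)c(O)c(CC=C(C)C)c1CCc1ccc(O)cc1 | target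

**Totals**
Total step count: 11. Longest linear sequence: 11 steps (1 → 17); compounds 5, 7 and 15 are bought.

**Three steps most likely to fail**

Step 10 (double prenyl coupling). The risks are mono-coupling at the two di-ortho-substituted positions, protodebromination and some reverse-prenyl isomer. The fallback removes the regiochemical question by coupling a plain allyl group and building the prenyl terminus afterwards. It sets out from 14: double Suzuki allylation with allylboronic acid pinacol ester (Pd(dppf)Cl2, K3PO4, THF–H2O, 70 °C) gives methyl 2,4-bis(methoxymethoxy)-6-{2-[4-(methoxymethoxy)phenyl]ethyl}-3,5-di(prop-2-en-1-yl)benzoate F2. Olefin cross-metathesis with excess 2-methylbut-2-ene (Grubbs II, CH2Cl2, 40 °C) then turns both allyl groups into prenyl groups, and the fallback comes back to the route at 16.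

Step 6 (aromatisation). The risks are over-bromination, partial loss of the benzyl ether in hot HBr/DMF and incomplete dehydrobromination. The fallback forms the ring already at the aromatic oxidation level, so no dehydrogenation is needed. It sets out from ester 2: the trianion of commercial methyl 3,5-dioxohexanoate (LDA, 3.3 equiv, THF, −78 to 0 °C) is acylated at its terminal carbon by 2 in an intermolecular Claisen condensation to give methyl 9-[4-(benzyloxy)phenyl]-3,5,7-trioxononanoate F1. Treatment with K2CO3 in MeOH at rt and then dilute HCl closes C2 onto the C7 ketone (intramolecular aldol condensation, dehydration, enolisation), and the fallback comes back to the route at 11, bypassing steps 2–6.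

Step 11 (acidic removal of three MOM groups next to two prenyl groups). The risks are acid-catalysed cyclisation of an ortho-prenyl phenol to a 2,2-dimethylchroman and addition of HCl or MeOH to the trisubstituted alkenes. The fallback changes the protecting groups so that the last step is basic. It sets out from triol 13: Ac2O, pyridine and DMAP give methyl 2,4-diacetoxy-6-[2-(4-acetoxyphenyl)ethyl]-3,5-dibromobenzoate F3. A neutral double Stille coupling with tributyl(3-methylbut-2-en-1-yl)stannane (Pd(PPh3)4, DMF, 100 °C) gives methyl 2,4-diacetoxy-6-[2-(4-acetoxyphenyl)ethyl]-3,5-bis(3-methylbut-2-en-1-yl)benzoate F4. K2CO3 in MeOH at rt then removes the acetates by transesterification, which cannot change the methyl ester, and the fallback comes back to the route at target 17.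

**Further compounds**
F1 | step 6 | methyl 9-[4-(benzyloxy)phenyl]-3,5,7-trioxononanoate | COC(=O)CC(=O)CC(=O)CC(=O)CCc1ccc(OCc2ccccc2)cc1
F2 | step 10 | methyl 2,4-bis(methoxymethoxy)-6-{2-[4-(methoxymethoxy)phenyl]ethyl}-3,5-di(prop-2-en-1-yl)benzoate | COCOc1ccc(CCc2c(CC=C)c(OCOC)c(CC=C)c(OCOC)c2C(=O)OC)cc1
F3 | step 11 | methyl 2,4-diacetoxy-6-[2-(4-acetoxyphenyl)ethyl]-3,5-dibromobenzoate | COC(=O)c1c(OC(C)=O)c(Br)c(OC(C)=O)c(Br)c1CCc1ccc(OC(C)=O)cc1
F4 | step 11 | methyl 2,4-diacetoxy-6-[2-(4-acetoxyphenyl)ethyl]-3,5-bis(3-methylbut-2-en-1-yl)benzoate | COC(=O)c1c(OC(C)=O)c(CC=C(C)C)c(OC(C)=O)c(CC=C(C)C)c1CCc1ccc(OC(C)=O)cc1
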